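I choose to bracket this flask rather than fit it, and I carry one quantity: the capacity ratio 90.0%, the charge of X over the charge of L, capped at one.

| flask | L | X | G | remark | time |
|---|---|---|---|---|---|
| zeta | 0.28 M (fed, over 3.0 min) | 0.18 M | 0.60 M | run made earlier |  |
| delta | 0.44 M (fed, over 3.0 min) | 0.18 M | 0.60 M | run made earlier |  |
| flask | 0.20 M (fed, over 3.0 min) | 0.180 M | 0.600 M |  | 15 min |

- zeta (time / min: L / %, Q / %): 2.00: 20.3, 47.2; 5.00: 36.5, 63.7; 10.0: 35.8, 66.1; 15.0: 35.8, 62.2
- delta (time / min: L / %, Q / %): 4.00: 56.8, 40.3; 8.00: 58.9, 41.5; 12.0: 59.8, 40.2; 15.0: 59.1, 40.6

(each reading ± 1 percentage point)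

1. part of the L that has reacted at 15 min
2. share of the unused X that is free and not bound as Z, at 15 min

- percentages count the whole charge, also what has not yet gone in
- the earlier runs do not show how much of X is bound; that part of a forecast is a guess

Zeta loses 0.180 M of L and delta 0.180 M, each matching the charge of X, so I read X as the limiting reagent and put the crossing of control at equal charges. The flask's L exceeds its X by 0.0200 M, just past that crossing.

From above, the capacity ratio plus one scatter on the zeta charge gives 91.4%. From below, zeta's Q reading at 2.00 min means a mean rate of 0.0661 M min⁻¹. I take L as staying at or below its reading up to then and X as staying below its charge, so I read the second-order constant as at least 6.46 M⁻¹ min⁻¹, an estimate that carries the scatter of those readings. If I let the flask's whole X and whole L start reacting only at the end of the feed, that constant leaves 0.00472 M of X at 15 min in my reckoning, an estimated floor of 87.6%. The readings do not show bound X, so I leave the free share unbracketed.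

The forecast says 89.8%, above my floor and below my top, holding that “the reaction is essentially finished”; its free share, 50%, is a stated guess.

The flask gives 90.1% reacted, level with its capacity ratio and inside my bracket, and a free share of 87.3%, 37 percentage points above the guess.

    L + X → E + Q (k = 0.410 M⁻¹ s⁻¹)
    X + E ⇌ Z, settled at all times (K = 130 M⁻¹)
    E + G ⇌ D (K = 380 M⁻¹, k = 1.40 M⁻¹ s⁻¹)
    L + E → J (k = 0.00770 M⁻¹ s⁻¹)

The shrinking supply of X holds the flask short of full use of L: the same run without that shrinkage reaches 100% against 90.1%. At 15.0 min the flask keeps 0.0379% of its charge of X as free X. For a neighbour flask charged with 0.50 M of L, the capacity ratio gives 36.0%, and that neighbour reacts 36.5%.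

(The runs are simulated for substances that don't exist; noise was put on by code.)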